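## Retrosynthetic overview

1. Numbering: C1 = ring CH bearing propyl, then O2, C3 (ester C=O), C4 … C26, N27, C28 (amide C=O). The 28-membered ring is the only ring; it is closed in step 20 by intramolecular B-alkyl Suzuki coupling at C19–C20, followed by global deprotection.
2. Key disconnection: C1–C28, together with the C1–O ester and the amide, by a catalytic asymmetric three-component Passerini union of acid 20, butanal 33 and isocyanide 32. The isocyanide carbon acts as a carbamoyl-anion equivalent that joins two carbonyl carbons and sets C1.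
3. Acid 20 comes from alkenylboronate 16 and the dihaloalkene linchpin 18 (site-selective Suzuki). 16 comes from iodide 4 (desymmetrised meso-anhydride, C4/C6) and chloride 12 (C11 by asymmetric alkylzinc addition, C15 by copper-catalysed allylic alkylation).
4. Isocyanide 32 comes from ethyl (S)-4-chloro-3-hydroxybutanoate (C25) and an allenylboronate (C22/C23 by anti-selective γ-borylallylboration and oxidation).

Assumption: the enantiomer of each chiral catalyst or ligand in steps 1, 4, 7, 15 and 19 is assigned by analogy with model reactions; if a pilot run shows the opposite sense, its mirror image (for (DHQD)2AQN the pseudo-enantiomer (DHQ)2AQN) is used.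

Abbreviations: TBS = tert-butyldimethylsilyl; Bpin = 4,4,5,5-tetramethyl-1,3,2-dioxaborolan-2-yl; Ipc = isopinocampheyl; 9-BBN = 9-borabicyclo[3.3.1]nonane.

## Route

Step 1
Reactants: 1 meso-2,4-dimethylglutaric anhydride
Product: 2 (2R,4S)-5-methoxy-2,4-dimethyl-5-oxopentanoic acid
Conditions: MeOH (10 equiv), (DHQD)2AQN (10 mol%), Et2O, −40 °C
Reagents that add atoms: methanol (CO)
Why: Cinchona-alkaloid-catalysed alcoholysis (desymmetrisation of a meso anhydride): the syn-1,3-dimethyl relationship is inherited from the meso substrate, and the catalyst's choice between the two enantiotopic carbonyls fixes C4 (S) and C6 (S) of the target.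

Step 2
Reactants: 2 (2R,4S)-5-methoxy-2,4-dimethyl-5-oxopentanoic acid
Product: 3 methyl (2S,4R)-5-hydroxy-2,4-dimethylpentanoate
Conditions: BH3·SMe2 (1.1 equiv), THF, 0 °C → rt; MeOH quench; used crude
Reagents that add atoms: none
Why: Chemoselective borane reduction of a carboxylic acid in the presence of a methyl ester (acyloxyborane activation); no stereocentre is touched.

Step 3
Reactants: 3 methyl (2S,4R)-5-hydroxy-2,4-dimethylpentanoate
Product: 4 methyl (2S,4R)-5-iodo-2,4-dimethylpentanoate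
Conditions: I2, PPh3, imidazole, CH2Cl2, 0 °C → rt
Reagents that add atoms: iodine (II)
Why: Appel-type iodination of the primary alcohol by SN2 displacement of the alkoxyphosphonium ion, run at once so that the hydroxy ester does not lactonise.

Step 4
Reactants: 5 4-chlorobutanal; 6 pent-4-enylmagnesium bromide
Product: 8 (S)-1-chloronon-8-en-4-ol, via di(pent-4-enyl)zinc 7 (not isolated)
Conditions: 6 (3 equiv), ZnCl2 (1.5 equiv), Et2O, then 1,4-dioxane and filtration; then 5, Ti(OiPr)4 (1.2 equiv), (1R,2R)-N,N'-bis(trifluoromethylsulfonyl)cyclohexane-1,2-diamine (8 mol%), toluene, −20 °C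
Reagents that add atoms: none
Why: Titanium–bis(sulfonamide)-catalysed enantioselective addition of a dialkylzinc to an aliphatic aldehyde; the (R,R)-ligand directs the pentenyl group to the Si face and sets the carbinol centre (C11 of the target, R there, S in 8 by CIP).

Step 5
Reactants: 8 (S)-1-chloronon-8-en-4-ol
Product: 9 tert-butyl{[(4S)-1-chloronon-8-en-4-yl]oxy}dimethylsilane
Conditions: TBSCl, imidazole, DMF, rt
Reagents that add atoms: tert-butyldimethylsilyl chloride (CC(C)(C)[Si](C)(C)Cl)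
Why: Standard imidazole-promoted silylation of a secondary alcohol; the stereocentre is not involved.

Step 6
Reactants: 9 tert-butyl{[(4S)-1-chloronon-8-en-4-yl]oxy}dimethylsilane; 10 (E)-1,4-dibromobut-2-ene
Product: 11 {[(4S,8E)-10-bromo-1-chlorodec-8-en-4-yl]oxy}(tert-butyl)dimethylsilane
Conditions: 10 (4 equiv), second-generation Grubbs catalyst (3 mol%), CH2Cl2, 40 °C
Reagents that add atoms: none
Why: Olefin cross-metathesis of a terminal alkene with an excess of a symmetrical internal alkene gives the (E)-allylic bromide; no stereocentre is formed.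

Step 7
Reactants: 11 {[(4S,8E)-10-bromo-1-chlorodec-8-en-4-yl]oxy}(tert-butyl)dimethylsilane
Product: 12 tert-butyl{[(4S,8R)-1-chloro-8-ethyldec-9-en-4-yl]oxy}dimethylsilane
Conditions: EtMgBr (1.2 equiv), CuBr·SMe2 (1 mol%), (R,R)-Taniaphos (1.1 mol%), CH2Cl2, −75 °C
Reagents that add atoms: ethylmagnesium bromide (CC[Mg]Br)
Why: Copper-catalysed asymmetric allylic alkylation of an (E)-allylic bromide by a Grignard reagent: ligand-controlled SN2' delivery of ethyl creates C15 (R) and the terminal vinyl group, the primary alkyl chloride being inert at −75 °C.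

Step 8
Reactants: 12 tert-butyl{[(4S,8R)-1-chloro-8-ethyldec-9-en-4-yl]oxy}dimethylsilane; 4 methyl (2S,4R)-5-iodo-2,4-dimethylpentanoate
Product: 14 methyl (2S,4S,9R,13R)-9-(tert-butyldimethylsilyloxy)-13-ethyl-2,4-dimethylpentadec-14-enoate, via Grignard reagent 13 (not isolated)
Conditions: 12, Mg turnings, THF, 65 °C; then 4 (0.8 equiv), Li2CuCl4 (3 mol%), NMP (4 equiv), THF, 0 °C
Reagents that add atoms: none
Why: Copper-catalysed (Kochi-type) sp3–sp3 cross-coupling of an alkyl Grignard reagent with a primary alkyl iodide, which under Li2CuCl4/NMP catalysis outruns addition to the hindered α-branched methyl ester; the bond forms between CH2 carbons, so no stereocentre is affected.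

Step 9
Reactants: 14 methyl (2S,4S,9R,13R)-9-(tert-butyldimethylsilyloxy)-13-ethyl-2,4-dimethylpentadec-14-enoate; 15 vinylboronic acid pinacol ester
Product: 16 methyl (2S,4S,9R,13R,14E)-9-(tert-butyldimethylsilyloxy)-13-ethyl-2,4-dimethyl-15-(4,4,5,5-tetramethyl-1,3,2-dioxaborolan-2-yl)pentadec-14-enoate
Conditions: 15 (3 equiv), second-generation Grubbs catalyst (5 mol%), CH2Cl2, 40 °C
Reagents that add atoms: none
Why: Olefin cross-metathesis with vinyl pinacol boronate gives the (E)-alkenylboronate, the allylic branch at C15 raising the E-selectivity; C16=C17 (E) is set here.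

Step 10
Reactants: 17 3-methoxyprop-1-yne
Product: 18 (E)-2-bromo-3-iodo-1-methoxyprop-2-ene
Conditions: IBr (1.05 equiv), CH2Cl2, −78 → 0 °C
Reagents that add atoms: iodine monobromide (BrI)
Why: Electrophilic anti-addition of iodine monobromide to a terminal alkyne (iodine at the terminal carbon, bromide opening the iodonium ion at the internal carbon) gives the trans-1-iodo-2-bromoalkene that encodes the C18=C19 geometry.

Step 11
Reactants: 16 methyl (2S,4S,9R,13R,14E)-9-(tert-butyldimethylsilyloxy)-13-ethyl-2,4-dimethyl-15-(4,4,5,5-tetramethyl-1,3,2-dioxaborolan-2-yl)pentadec-14-enoate; 18 (E)-2-bromo-3-iodo-1-methoxyprop-2-ene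
Product: 20 (2S,4S,9R,13R,14E,16E)-17-bromo-9-(tert-butyldimethylsilyloxy)-13-ethyl-18-methoxy-2,4-dimethyloctadeca-14,16-dienoic acid, via bromodiene methyl ester 19 (not isolated)
Conditions: 18 (1.3 equiv), Pd(dppf)Cl2 (5 mol%), K3PO4 (3 M aq.), THF, rt; then LiOH (5 equiv), MeOH/H2O, 40 °C; HCl work-up
Reagents that add atoms: lithium hydroxide ([Li+].[OH-])
Why: Site-selective Suzuki–Miyaura coupling at the C–I bond (oxidative addition far faster than at the hindered C–Br bond) with retention of both alkene geometries, followed in the same flask by ester saponification; this fixes C17 cis to CH2OMe on C18=C19.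

Step 12
Reactants: 21 ethyl (S)-4-chloro-3-hydroxybutanoate
Product: 22 ethyl (S)-4-azido-3-hydroxybutanoate
Conditions: NaN3 (1.5 equiv), DMF, 85 °C
Reagents that add atoms: sodium azide ([Na+].[N-]=[N+]=[N-])
Why: SN2 displacement of the primary chloride by azide; the C25 stereocentre comes from the chiral pool and is not the reacting carbon.

Step 13
Reactants: 22 ethyl (S)-4-azido-3-hydroxybutanoate
Product: 23 ethyl (S)-4-azido-3-(tert-butyldimethylsilyloxy)butanoate
Conditions: TBSCl, imidazole, DMF, rt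
Reagents that add atoms: tert-butyldimethylsilyl chloride (CC(C)(C)[Si](C)(C)Cl)
Why: Standard silylation of the secondary alcohol, which also blocks β-elimination in the aldehyde made next.

Step 14
Reactants: 23 ethyl (S)-4-azido-3-(tert-butyldimethylsilyloxy)butanoate
Product: 24 (S)-4-azido-3-(tert-butyldimethylsilyloxy)butanal
Conditions: DIBAL-H (1.1 equiv), CH2Cl2, −78 °C; Rochelle salt work-up
Reagents that add atoms: none
Why: Partial reduction of an ester to the aldehyde by DIBAL-H through a tetrahedral aluminate that is stable at −78 °C; the azide is inert at this temperature.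

Step 15
Reactants: 24 (S)-4-azido-3-(tert-butyldimethylsilyloxy)butanal; 25 allenylboronic acid pinacol ester
Product: 28 (3R,4S,6S)-7-azido-6-(tert-butyldimethylsilyloxy)hept-1-ene-3,4-diol, via allylborane 26 (not isolated), via borinate adduct 27 (not isolated)
Conditions: 25, (+)-Ipc2BH [from (−)-α-pinene], Et2O, 0 °C → rt; then 24, −78 °C; then NaOH (3 M aq.), H2O2 (30%), rt
Reagents that add atoms: hydrogen peroxide (OO)
Why: Brown-type asymmetric γ-borylallylboration then oxidation: hydroboration of the allenylboronate gives the (E)-γ-boryl allylborane, whose chair transition state gives the anti C–O/C–B pair; the Ipc groups direct attack to the Re face of 24 (C23 S), and stereoretentive C–B oxidation gives the anti diol (C22 R).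

Step 16
Reactants: 28 (3R,4S,6S)-7-azido-6-(tert-butyldimethylsilyloxy)hept-1-ene-3,4-diol
Product: 29 {[(2S)-1-azido-3-[(4S,5R)-5-ethenyl-2,2-dimethyl-1,3-dioxolan-4-yl]propan-2-yl]oxy}(tert-butyl)dimethylsilane
Conditions: 2,2-dimethoxypropane, PPTS (5 mol%), CH2Cl2, rt
Reagents that add atoms: 2,2-dimethoxypropane (COC(C)(C)OC)
Why: Acid-catalysed transacetalisation protects the 1,2-diol as its isopropylidene acetal; no stereocentre is changed.

Step 17
Reactants: 29 {[(2S)-1-azido-3-[(4S,5R)-5-ethenyl-2,2-dimethyl-1,3-dioxolan-4-yl]propan-2-yl]oxy}(tert-butyl)dimethylsilane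
Product: 31 N-{(2S)-2-(tert-butyldimethylsilyloxy)-3-[(4S,5R)-5-ethenyl-2,2-dimethyl-1,3-dioxolan-4-yl]propyl}formamide, via amine 30 (not isolated)
Conditions: PPh3, THF/H2O, 50 °C; then HCO2Et, 55 °C
Reagents that add atoms: ethyl formate (CCOC=O)
Why: Staudinger reduction of the azide followed by N-formylation of the primary amine with ethyl formate; no stereocentre is involved.

Step 18
Reactants: 31 N-{(2S)-2-(tert-butyldimethylsilyloxy)-3-[(4S,5R)-5-ethenyl-2,2-dimethyl-1,3-dioxolan-4-yl]propyl}formamide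
Product: 32 tert-butyl{[(2S)-1-[(4S,5R)-5-ethenyl-2,2-dimethyl-1,3-dioxolan-4-yl]-3-isocyanopropan-2-yl]oxy}dimethylsilane
Conditions: POCl3 (1.1 equiv), Et3N (3 equiv), CH2Cl2, −30 → 0 °C
Reagents that add atoms: none
Why: Dehydration of an N-alkylformamide to the isocyanide with POCl3/Et3N; silyl ether and acetal tolerate the basic medium.

Step 19
Reactants: 20 (2S,4S,9R,13R,14E,16E)-17-bromo-9-(tert-butyldimethylsilyloxy)-13-ethyl-18-methoxy-2,4-dimethyloctadeca-14,16-dienoic acid; 33 butanal; 32 tert-butyl{[(2S)-1-[(4S,5R)-5-ethenyl-2,2-dimethyl-1,3-dioxolan-4-yl]-3-isocyanopropan-2-yl]oxy}dimethylsilane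
Product: 34 (2S)-1-{[(2S)-2-(tert-butyldimethylsilyloxy)-3-[(4S,5R)-5-ethenyl-2,2-dimethyl-1,3-dioxolan-4-yl]propyl]amino}-1-oxopentan-2-yl (2S,4S,9R,13R,14E,16E)-17-bromo-9-(tert-butyldimethylsilyloxy)-13-ethyl-18-methoxy-2,4-dimethyloctadeca-14,16-dienoate
Conditions: 33 (3 equiv), (R)-TRIP [3,3'-bis(2,4,6-triisopropylphenyl)-1,1'-binaphthyl-2,2'-diyl hydrogen phosphate] (10 mol%), CHCl3, 4 Å MS, 0 °C → rt
Reagents that add atoms: none
Why: Proposed new method: the isocyanide carbon of 32 attacks, as a carbamoyl-anion equivalent, the aldehyde carbon of 33 held in the hydrogen-bonded heterodimer of acid 20 and the chiral phosphoric acid, the nitrilium ion is captured by the carboxylate and a Mumm acyl shift gives the α-acyloxy amide, so that C1–C28, the C1–O ester and the amide form in one operation with C1 (S) fixed by the catalyst shielding one aldehyde face; the closest known reaction is the chiral-phosphoric-acid-catalysed enantioselective three-component Passerini reaction of aliphatic aldehydes, here extended to a primary alkyl isocyanide and two chiral partners.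

Step 20
Reactants: 34 (2S)-1-{[(2S)-2-(tert-butyldimethylsilyloxy)-3-[(4S,5R)-5-ethenyl-2,2-dimethyl-1,3-dioxolan-4-yl]propyl]amino}-1-oxopentan-2-yl (2S,4S,9R,13R,14E,16E)-17-bromo-9-(tert-butyldimethylsilyloxy)-13-ethyl-18-methoxy-2,4-dimethyloctadeca-14,16-dienoate
Product: 36 protected macrocycle (11,25-di-O-TBS-22,23-O-isopropylidene derivative of 37), via alkylborane 35 (not isolated)
Conditions: 9-BBN-H (2 equiv), THF, rt; then syringe-pump addition to Pd(dppf)Cl2 (20 mol%), AsPh3 (20 mol%), Cs2CO3 (3 equiv), DMF/THF/H2O, 45 °C, final concentration 1 mM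
Reagents that add atoms: none
Why: Chemoselective hydroboration of the only monosubstituted alkene with 9-BBN-H, then intramolecular B-alkyl Suzuki–Miyaura coupling with the alkenyl bromide under high dilution, closes the 28-membered ring at C19–C20 with retention of the C18=C19 geometry.

Step 21
Reactants: 36 protected macrocycle (11,25-di-O-TBS-22,23-O-isopropylidene derivative of 37)
Product: 37 CNP0221503.3
Conditions: HF (48% aq.), MeCN, 0 °C → rt
Reagents that add atoms: none
Why: Acid-mediated global deprotection: HF cleaves both silyl ethers and the aqueous acid hydrolyses the isopropylidene acetal, while ester, amide, diene and allylic methyl ether are stable to these mild conditions.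

## Compound list

1 | meso-2,4-dimethylglutaric anhydride [(3R,5S)-3,5-dimethyloxane-2,6-dione] | C[C@@H]1C[C@H](C)C(=O)OC1=O | starting material
2 | (2R,4S)-5-methoxy-2,4-dimethyl-5-oxopentanoic acid | COC(=O)[C@@H](C)C[C@@H](C)C(=O)O | intermediate
3 | methyl (2S,4R)-5-hydroxy-2,4-dimethylpentanoate | COC(=O)[C@@H](C)C[C@@H](C)CO | intermediate
4 | methyl (2S,4R)-5-iodo-2,4-dimethylpentanoate | COC(=O)[C@@H](C)C[C@@H](C)CI | intermediate
5 | 4-chlorobutanal | ClCCCC=O | starting material
6 | pent-4-enylmagnesium bromide | C=CCCC[Mg]Br | starting material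
7 | di(pent-4-enyl)zinc (not isolated) | C=CCCC[Zn]CCCC=C | intermediate
8 | (S)-1-chloronon-8-en-4-ol | ClCCC[C@@H](O)CCCC=C | intermediate
9 | tert-butyl{[(4S)-1-chloronon-8-en-4-yl]oxy}dimethylsilane | ClCCC[C@@H](O[Si](C)(C)C(C)(C)C)CCCC=C | intermediate
10 | (E)-1,4-dibromobut-2-ene | BrC/C=C/CBr | starting material
11 | {[(4S,8E)-10-bromo-1-chlorodec-8-en-4-yl]oxy}(tert-butyl)dimethylsilane | ClCCC[C@@H](O[Si](C)(C)C(C)(C)C)CCC/C=C/CBr | intermediate
12 | tert-butyl{[(4S,8R)-1-chloro-8-ethyldec-9-en-4-yl]oxy}dimethylsilane | ClCCC[C@@H](O[Si](C)(C)C(C)(C)C)CCC[C@@H](CC)C=C | intermediate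
13 | [(4S,8R)-4-(tert-butyldimethylsilyloxy)-8-ethyldec-9-en-1-yl]magnesium chloride (not isolated) | Cl[Mg]CCC[C@@H](O[Si](C)(C)C(C)(C)C)CCC[C@@H](CC)C=C | intermediate
14 | methyl (2S,4S,9R,13R)-9-(tert-butyldimethylsilyloxy)-13-ethyl-2,4-dimethylpentadec-14-enoate | COC(=O)[C@@H](C)C[C@@H](C)CCCC[C@@H](O[Si](C)(C)C(C)(C)C)CCC[C@@H](CC)C=C | intermediate
15 | vinylboronic acid pinacol ester | C=CB1OC(C)(C)C(C)(C)O1 | starting material
16 | methyl (2S,4S,9R,13R,14E)-9-(tert-butyldimethylsilyloxy)-13-ethyl-2,4-dimethyl-15-(4,4,5,5-tetramethyl-1,3,2-dioxaborolan-2-yl)pentadec-14-enoate | COC(=O)[C@@H](C)C[C@@H](C)CCCC[C@@H](O[Si](C)(C)C(C)(C)C)CCC[C@@H](CC)/C=C/B1OC(C)(C)C(C)(C)O1 | intermediate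
17 | 3-methoxyprop-1-yne (methyl propargyl ether) | COCC#C | starting material
18 | (E)-2-bromo-3-iodo-1-methoxyprop-2-ene | COC/C(Br)=C\I | intermediate
19 | methyl (2S,4S,9R,13R,14E,16E)-17-bromo-9-(tert-butyldimethylsilyloxy)-13-ethyl-18-methoxy-2,4-dimethyloctadeca-14,16-dienoate (not isolated) | COC(=O)[C@@H](C)C[C@@H](C)CCCC[C@@H](O[Si](C)(C)C(C)(C)C)CCC[C@@H](CC)/C=C/C=C(\COC)Br | intermediate
20 | (2S,4S,9R,13R,14E,16E)-17-bromo-9-(tert-butyldimethylsilyloxy)-13-ethyl-18-methoxy-2,4-dimethyloctadeca-14,16-dienoic acid | OC(=O)[C@@H](C)C[C@@H](C)CCCC[C@@H](O[Si](C)(C)C(C)(C)C)CCC[C@@H](CC)/C=C/C=C(\COC)Br | intermediate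
21 | ethyl (S)-4-chloro-3-hydroxybutanoate | CCOC(=O)C[C@H](O)CCl | starting material
22 | ethyl (S)-4-azido-3-hydroxybutanoate | CCOC(=O)C[C@H](O)CN=[N+]=[N-] | intermediate
23 | ethyl (S)-4-azido-3-(tert-butyldimethylsilyloxy)butanoate | CCOC(=O)C[C@H](O[Si](C)(C)C(C)(C)C)CN=[N+]=[N-] | intermediate
24 | (S)-4-azido-3-(tert-butyldimethylsilyloxy)butanal | O=CC[C@H](O[Si](C)(C)C(C)(C)C)CN=[N+]=[N-] | intermediate
25 | allenylboronic acid pinacol ester | C=C=CB1OC(C)(C)C(C)(C)O1 | starting material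
26 | (E)-[3-(4,4,5,5-tetramethyl-1,3,2-dioxaborolan-2-yl)allyl]bis(isopinocampheyl)borane (not isolated) | CC1(C)OB(/C=C/CB([C@H]2C[C@H]3C[C@@H]([C@@H]2C)C3(C)C)[C@H]2C[C@H]3C[C@@H]([C@@H]2C)C3(C)C)OC1(C)C | intermediate
27 | bis(isopinocampheyl)borinate of (3R,4S,6S)-7-azido-6-(tert-butyldimethylsilyloxy)-3-(pinacolatoboryl)hept-1-en-4-ol (not isolated) | C=C[C@@H](B1OC(C)(C)C(C)(C)O1)[C@@H](OB([C@H]2C[C@H]3C[C@@H]([C@@H]2C)C3(C)C)[C@H]2C[C@H]3C[C@@H]([C@@H]2C)C3(C)C)C[C@H](O[Si](C)(C)C(C)(C)C)CN=[N+]=[N-] | intermediate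
28 | (3R,4S,6S)-7-azido-6-(tert-butyldimethylsilyloxy)hept-1-ene-3,4-diol | C=C[C@@H](O)[C@@H](O)C[C@H](O[Si](C)(C)C(C)(C)C)CN=[N+]=[N-] | intermediate
29 | {[(2S)-1-azido-3-[(4S,5R)-5-ethenyl-2,2-dimethyl-1,3-dioxolan-4-yl]propan-2-yl]oxy}(tert-butyl)dimethylsilane | C=C[C@@H](OC1(C)C)[C@@H](O1)C[C@H](O[Si](C)(C)C(C)(C)C)CN=[N+]=[N-] | intermediate
30 | (2S)-2-(tert-butyldimethylsilyloxy)-3-[(4S,5R)-5-ethenyl-2,2-dimethyl-1,3-dioxolan-4-yl]propan-1-amine (not isolated) | C=C[C@@H](OC1(C)C)[C@@H](O1)C[C@H](O[Si](C)(C)C(C)(C)C)CN | intermediate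
31 | N-{(2S)-2-(tert-butyldimethylsilyloxy)-3-[(4S,5R)-5-ethenyl-2,2-dimethyl-1,3-dioxolan-4-yl]propyl}formamide | C=C[C@@H](OC1(C)C)[C@@H](O1)C[C@H](O[Si](C)(C)C(C)(C)C)CNC=O | intermediate
32 | tert-butyl{[(2S)-1-[(4S,5R)-5-ethenyl-2,2-dimethyl-1,3-dioxolan-4-yl]-3-isocyanopropan-2-yl]oxy}dimethylsilane | C=C[C@@H](OC1(C)C)[C@@H](O1)C[C@H](O[Si](C)(C)C(C)(C)C)C[N+]#[C-] | intermediate
33 | butanal | CCCC=O | starting material
34 | Passerini adduct: (2S)-1-{[(2S)-2-(tert-butyldimethylsilyloxy)-3-[(4S,5R)-5-ethenyl-2,2-dimethyl-1,3-dioxolan-4-yl]propyl]amino}-1-oxopentan-2-yl ester of acid 20 | CCC[C@H](OC(=O)[C@@H](C)C[C@@H](C)CCCC[C@@H](O[Si](C)(C)C(C)(C)C)CCC[C@@H](CC)/C=C/C=C(\COC)Br)C(=O)NC[C@@H](O[Si](C)(C)C(C)(C)C)C[C@H](OC1(C)C)[C@H](O1)C=C | intermediate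
35 | B-alkyl-9-BBN adduct of 34 at C20 (not isolated) | CCC[C@H](OC(=O)[C@@H](C)C[C@@H](C)CCCC[C@@H](O[Si](C)(C)C(C)(C)C)CCC[C@@H](CC)/C=C/C=C(\COC)Br)C(=O)NC[C@@H](O[Si](C)(C)C(C)(C)C)C[C@H](OC1(C)C)[C@H](O1)CCB1C2CCCC1CCC2 | intermediate
36 | protected macrocycle (11,25-di-O-TBS-22,23-O-isopropylidene derivative of 37) | CCC[C@@H]1OC(=O)[C@@H](C)C[C@@H](C)CCCC[C@@H](O[Si](C)(C)C(C)(C)C)CCC[C@@H](CC)/C=C/C=C(\COC)CC[C@@H](OC2(C)C)[C@@H](O2)C[C@H](O[Si](C)(C)C(C)(C)C)CNC1=O | intermediate
37 | CNP0221503.3 | CCC[C@@H]1OC(=O)[C@@H](C)C[C@@H](C)CCCC[C@@H](O)CCC[C@@H](CC)/C=C/C=C(\COC)CC[C@@H](O)[C@@H](O)C[C@H](O)CNC1=O | target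

## Step count and risk

Total steps: 21. Longest linear sequence: 10 steps (4, 5, 6, 7, 8, 9, 11, 19, 20, 21; the isocyanide branch 12–18 followed by 19–21 is equally long).

The three steps most likely to fail:

Step 19 (Passerini union). Catalyst control of C1 with a primary alkyl isocyanide and two chiral partners is beyond demonstrated scope, and an unselective background reaction would give both C1 epimers. The fallback sets out from amine 30 (isolated after the Staudinger stage of step 17) and acid 20. Amine 30 is coupled with commercial (S)-2-hydroxypentanoic acid F1 (EDC·HCl, HOBt, CH2Cl2) to give the hydroxy amide F2. Its secondary hydroxyl is then acylated with 20 under Yamaguchi conditions (2,4,6-trichlorobenzoyl chloride, Et3N, then DMAP, toluene). This comes back to the route at 34, with C1 taken from the chiral pool and two classical bond formations replacing steps 18 and 19.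

Step 20 (macrocyclic B-alkyl Suzuki). The α-acyloxy amide of 34 is sensitive to aqueous base, and the ring closure competes with oligomerisation and protodeboronation. The fallback sets out from formamide 31 and ester 19 (isolated before the saponification stage of step 11) and makes the Passerini reaction the ring-closing event. Formamide 31 is hydroborated with 9-BBN-H to the alkylborane F3. Intermolecular B-alkyl Suzuki coupling of F3 with 19 (Pd(dppf)Cl2, AsPh3, Cs2CO3, DMF/H2O) gives the open-chain formamide ester F4. Dehydration (POCl3, Et3N) gives the isocyanide ester F5, and saponification (LiOH; isocyanides are base-stable) gives the isocyano acid F6. F6 is added slowly to excess butanal 33 and the phosphoric acid catalyst at high dilution, so that the base-labile ester is formed only after all basic steps. This comes back to the route at 36.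

Step 8 (copper-catalysed sp3–sp3 coupling). The β-branched iodide is slow, and the Grignard reagent can attack the methyl ester or undergo halogen–metal exchange. The fallback sets out from chloride 12 and iodide 4 and reverses the roles of the partners. Finkelstein exchange of 12 (NaI, acetone, reflux) gives the iodide F7. Zinc insertion into 4 (Zn dust, DMA) gives the ester-tolerant alkylzinc iodide F8. Nickel-catalysed alkyl–alkyl Negishi coupling of F8 with F7 (Ni(cod)2, (S,S)-s-Bu-Pybox, DMA, rt) comes back to the route at 14.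

## Further compounds

F1 | step 19 | (S)-2-hydroxypentanoic acid | CCC[C@H](O)C(=O)O
F2 | step 19 | (2S)-N-{(2S)-2-(tert-butyldimethylsilyloxy)-3-[(4S,5R)-5-ethenyl-2,2-dimethyl-1,3-dioxolan-4-yl]propyl}-2-hydroxypentanamide | CCC[C@H](O)C(=O)NC[C@@H](O[Si](C)(C)C(C)(C)C)C[C@H](OC1(C)C)[C@H](O1)C=C
F3 | step 20 | B-alkyl-9-BBN adduct of formamide 31 | O=CNC[C@@H](O[Si](C)(C)C(C)(C)C)C[C@H](OC1(C)C)[C@H](O1)CCB1C2CCCC1CCC2
F4 | step 20 | open-chain formamide methyl ester (C19–C20 coupled) | COC(=O)[C@@H](C)C[C@@H](C)CCCC[C@@H](O[Si](C)(C)C(C)(C)C)CCC[C@@H](CC)/C=C/C=C(\COC)CC[C@@H](OC1(C)C)[C@@H](O1)C[C@H](O[Si](C)(C)C(C)(C)C)CNC=O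
F5 | step 20 | open-chain isocyanide methyl ester | COC(=O)[C@@H](C)C[C@@H](C)CCCC[C@@H](O[Si](C)(C)C(C)(C)C)CCC[C@@H](CC)/C=C/C=C(\COC)CC[C@@H](OC1(C)C)[C@@H](O1)C[C@H](O[Si](C)(C)C(C)(C)C)C[N+]#[C-]
F6 | step 20 | open-chain isocyano acid | OC(=O)[C@@H](C)C[C@@H](C)CCCC[C@@H](O[Si](C)(C)C(C)(C)C)CCC[C@@H](CC)/C=C/C=C(\COC)CC[C@@H](OC1(C)C)[C@@H](O1)C[C@H](O[Si](C)(C)C(C)(C)C)C[N+]#[C-]
F7 | step 8 | tert-butyl{[(4S,8R)-8-ethyl-1-iododec-9-en-4-yl]oxy}dimethylsilane | ICCC[C@@H](O[Si](C)(C)C(C)(C)C)CCC[C@@H](CC)C=C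
F8 | step 8 | [(2R,4S)-5-methoxy-2,4-dimethyl-5-oxopentyl]zinc iodide | COC(=O)[C@@H](C)C[C@@H](C)C[Zn]I
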